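Daucane numbering: C1 quaternary ring-fusion carbon, C4 isopropyl carbinol, C5 ring-fusion CH, C6 ester carbon, C8/C9 epoxide carbons. The seven-membered ring is opened between C8 and C9: the epoxide is traced to a trisubstituted C8=C9 alkene, and that to an allyl group on C1 and a methallyl carbinol at C6 of a trans-1,2-disubstituted cyclopentane. Ring-closing metathesis of this unprotected diene diol closes the cycloheptene of the trans-hydroazulene in one operation and leaves the alkene homoallylic to the C6 hydroxyl, which directs epoxidation to the α face. The cyclopentane is cut out of (S)-terpinen-4-ol (its carbinol carbon becomes C4); C5 and C1 are set by a silicon-tethered radical cyclization–allylation.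

Key step: step 9

Remark: (S)-(+)-terpinen-4-ol is taken as commercially available in high enantiomeric purity. Further atom labels: C2 and C3 are the cyclopentane CH2 groups, C7 the CH2 between C6 and C8, C10 the CH2 between C9 and C1; C8 carries the methyl and C9 the hydrogen. α is the face of H5 and of the epoxide oxygen; β is the face of the C1 methyl and the C4 hydroxyl.

Step 1
Reactants: 1 (S)-(+)-terpinen-4-ol
Product: 3 (3S)-3-hydroxy-6-oxo-3-(propan-2-yl)heptanal, via secondary ozonide 2 (not isolated)
Conditions: O3, CH2Cl2, −78 °C; then Me2S, −78 °C to 25 °C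
Reagents that add atoms: ozone, [O-][O+]=O
Why: Ozonolysis with reductive work-up (Criegee mechanism) cleaves the only C=C to a methyl ketone and an aldehyde and leaves the tertiary carbinol stereocenter, the future C4, untouched.

Step 2
Reactants: 3 (3S)-3-hydroxy-6-oxo-3-(propan-2-yl)heptanal
Product: 4 (5R)-5-hydroxy-2-methyl-5-(propan-2-yl)cyclopent-1-ene-1-carbaldehyde
Conditions: piperidine (0.2 equiv), AcOH (0.2 equiv), toluene, 25 °C
Reagents that add atoms: none
Why: Amine-catalysed intramolecular aldol condensation, in which the enamine of the aldehyde adds 5-exo to the methyl ketone and water is lost, should give the cyclopentene carbaldehyde as it does for related 6-oxoheptanals; no stereocenter is formed.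

Step 3
Reactants: 4 (5R)-5-hydroxy-2-methyl-5-(propan-2-yl)cyclopent-1-ene-1-carbaldehyde
Product: 5 (1R)-3-methyl-1-(propan-2-yl)cyclopent-2-en-1-ol
Conditions: RhCl(PPh3)3 (1.1 equiv), toluene, 110 °C
Reagents that add atoms: none
Why: Tsuji–Wilkinson decarbonylation (formyl C–H oxidative addition to monovalent rhodium, CO de-insertion, C–H reductive elimination) replaces CHO by H without moving the alkene, which frees C5 as an unsubstituted alkene carbon for the next C–C bond.

Step 4
Reactants: 5 (1R)-3-methyl-1-(propan-2-yl)cyclopent-2-en-1-ol; 6 (bromomethyl)chlorodimethylsilane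
Product: 7 (bromomethyl)dimethyl{[(1R)-3-methyl-1-(propan-2-yl)cyclopent-2-en-1-yl]oxy}silane
Conditions: Et3N, DMAP (cat.), CH2Cl2, 0 °C to 25 °C
Reagents that add atoms: none
Why: Silyl ether formation at the tertiary allylic hydroxyl installs the bromomethylsilyl radical tether on the C4 oxygen; no stereocenter is affected.

Step 5
Reactants: 7 (bromomethyl)dimethyl{[(1R)-3-methyl-1-(propan-2-yl)cyclopent-2-en-1-yl]oxy}silane; 8 allyltributylstannane
Product: 9 (1R,5R,6R)-3,3,6-trimethyl-6-(prop-2-en-1-yl)-1-(propan-2-yl)-2-oxa-3-silabicyclo[3.3.0]octane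
Conditions: 8 (3 equiv), AIBN (0.2 equiv, in portions), benzene (0.02 M), 80 °C
Reagents that add atoms: none
Why: Silicon-tethered radical cyclization with Keck allyl transfer: the α-silyl radical closes 5-exo-trig onto C5 on the face of the C4 oxygen (cis-fused ring, sets C5), and the tertiary C1 radical is then allylated on the convex face, anti to the new C5–CH2 bond (sets C1 with allyl α and methyl β).

Step 6
Reactants: 9 (1R,5R,6R)-3,3,6-trimethyl-6-(prop-2-en-1-yl)-1-(propan-2-yl)-2-oxa-3-silabicyclo[3.3.0]octane
Product: 10 (1R,2S,3R)-2-(hydroxymethyl)-3-methyl-3-(prop-2-en-1-yl)-1-(propan-2-yl)cyclopentan-1-ol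
Conditions: H2O2 (30% aq.), KF, KHCO3, THF/MeOH, 50 °C
Reagents that add atoms: hydrogen peroxide, OO
Why: Tamao–Fleming oxidation turns the C–Si bond into C–OH with retention, so the tether carbon becomes the C6 hydroxymethyl group and the C4 hydroxyl is released, while the terminal alkene is inert.

Step 7
Reactants: 10 (1R,2S,3R)-2-(hydroxymethyl)-3-methyl-3-(prop-2-en-1-yl)-1-(propan-2-yl)cyclopentan-1-ol
Product: 11 (1R,2R,5R)-2-hydroxy-5-methyl-5-(prop-2-en-1-yl)-2-(propan-2-yl)cyclopentane-1-carbaldehyde
Conditions: TEMPO (0.1 equiv), PhI(OAc)2 (1.2 equiv), CH2Cl2, 25 °C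
Reagents that add atoms: none
Why: Oxoammonium (TEMPO) oxidation is selective for the primary alcohol and stops at the aldehyde; the C5 configuration (formyl cis to the hydroxyl, trans to isopropyl and allyl) should also be the thermodynamic one, so epimerization is no threat.

Step 8
Reactants: 11 (1R,2R,5R)-2-hydroxy-5-methyl-5-(prop-2-en-1-yl)-2-(propan-2-yl)cyclopentane-1-carbaldehyde; 12 methallylmagnesium chloride
Product: 13 (1R,2S,3R)-2-[(1S)-1-hydroxy-3-methylbut-3-en-1-yl]-3-methyl-3-(prop-2-en-1-yl)-1-(propan-2-yl)cyclopentan-1-ol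
Conditions: 12 (3 equiv, THF), −78 °C, aldehyde added to the Grignard reagent; aq. NH4Cl
Reagents that add atoms: none
Why: Chelation-controlled Grignard addition: the magnesium alkoxide of the C4 hydroxyl binds the aldehyde oxygen in a six-membered chelate, and the methallyl group should attack the carbonyl face turned away from the quaternary C1 (past H5), which sets C6 as S.

Step 9
Reactants: 13 (1R,2S,3R)-2-[(1S)-1-hydroxy-3-methylbut-3-en-1-yl]-3-methyl-3-(prop-2-en-1-yl)-1-(propan-2-yl)cyclopentan-1-ol
Product: 14 (3R,3aS,4S,8aR)-6,8a-dimethyl-3-(propan-2-yl)-1,2,3,3a,4,5,8,8a-octahydroazulene-3,4-diol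
Conditions: second-generation Grubbs catalyst RuCl2(=CHPh)(H2IMes)(PCy3) (5 mol %), CH2Cl2 (0.005 M), 40 °C
Reagents that add atoms: none
Why: Olefin metathesis by the Chauvin mechanism: the ruthenium carbene initiates at the monosubstituted allyl alkene (C9), and the new alkylidene adds intramolecularly to the 1,1-disubstituted methallyl alkene (C8) through a ruthenacyclobutane that collapses to the C8=C9 bond and ethene. The closest known reaction type is ring-closing metathesis of an allyl/methallyl diene to a trisubstituted cycloheptene with a second-generation ruthenium carbene. The one ring that closes is the seven-membered carbocycle (C1, C10, C9, C8, C7, C6, C5), formed by ring-closing metathesis across the trans-disposed C1 and C5 side chains to give the trans-fused bicyclo[5.3.0]decene. No stereocenter is created; C1, C4, C5 and C6 are carried through unchanged and fix the trans ring fusion. The step needs cyclization to outrun oligomerization, which is secured by high dilution, by the vicinal trans arrangement on the cyclopentane that keeps both alkenes within reach, and by the 1,1-disubstituted alkene, which does not homodimerize; the catalyst tolerates the free hydroxyls.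

Step 10
Reactants: 14 (3R,3aS,4S,8aR)-6,8a-dimethyl-3-(propan-2-yl)-1,2,3,3a,4,5,8,8a-octahydroazulene-3,4-diol
Product: 15 8α,9α-epoxydaucane-4β,6α-diol
Conditions: VO(acac)2 (5 mol %), t-BuOOH (1.5 equiv), CH2Cl2, 0 °C to 25 °C
Reagents that add atoms: tert-butyl hydroperoxide, CC(C)(C)OO
Why: Vanadium-catalysed hydroxyl-directed epoxidation: the homoallylic C6 hydroxyl (α) binds the vanadium peroxide and should deliver oxygen to the α face of the C8=C9 alkene, setting C8 and C9, while the angular C1 methyl screens the β face.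

Step 11
Reactants: 15 8α,9α-epoxydaucane-4β,6α-diol; 16 4-acetoxybenzoyl chloride
Product: 18 target, via aryl acetate 17 (not isolated)
Conditions: 16 (1.5 equiv), Et3N, DMAP (0.2 equiv), CH2Cl2, 0 °C to 25 °C; then pyrrolidine (5 equiv), 25 °C
Reagents that add atoms: none
Why: DMAP-catalysed acylation can occur only at the secondary C6 hydroxyl (the C4 hydroxyl is tertiary), and the phenolic acetate, an activated aryl ester, should then be cleaved chemoselectively by aminolysis without touching the hindered alkyl benzoate or the epoxide.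

Compound list
1 | (S)-(+)-terpinen-4-ol, (1S)-4-methyl-1-(propan-2-yl)cyclohex-3-en-1-ol | CC(C)[C@]1(O)CCC(C)=CC1 | starting material
2 | secondary ozonide of 1, 1-methyl-4-(propan-2-yl)-7,8,9-trioxabicyclo[4.2.1]nonan-4-ol (carbinol carbon as in 1, mixture at the two acetal carbons) | CC(C)[C@]1(O)CCC2(C)OOC(C1)O2 | intermediate
3 | (3S)-3-hydroxy-6-oxo-3-(propan-2-yl)heptanal | CC(C)[C@@](O)(CC=O)CCC(C)=O | intermediate
4 | (5R)-5-hydroxy-2-methyl-5-(propan-2-yl)cyclopent-1-ene-1-carbaldehyde | CC(C)[C@]1(O)CCC(C)=C1C=O | intermediate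
5 | (1R)-3-methyl-1-(propan-2-yl)cyclopent-2-en-1-ol | CC(C)[C@]1(O)CCC(C)=C1 | intermediate
6 | (bromomethyl)chlorodimethylsilane | C[Si](C)(Cl)CBr | starting material
7 | (bromomethyl)dimethyl{[(1R)-3-methyl-1-(propan-2-yl)cyclopent-2-en-1-yl]oxy}silane | CC(C)[C@]1(O[Si](C)(C)CBr)CCC(C)=C1 | intermediate
8 | allyltributylstannane | C=CC[Sn](CCCC)(CCCC)CCCC | starting material
9 | (1R,5R,6R)-3,3,6-trimethyl-6-(prop-2-en-1-yl)-1-(propan-2-yl)-2-oxa-3-silabicyclo[3.3.0]octane (cis-fused; allyl trans to the ring CH2) | CC(C)[C@]12CC[C@](C)(CC=C)[C@H]1C[Si](C)(C)O2 | intermediate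
10 | (1R,2S,3R)-2-(hydroxymethyl)-3-methyl-3-(prop-2-en-1-yl)-1-(propan-2-yl)cyclopentan-1-ol | CC(C)[C@]1(O)CC[C@](C)(CC=C)[C@H]1CO | intermediate
11 | (1R,2R,5R)-2-hydroxy-5-methyl-5-(prop-2-en-1-yl)-2-(propan-2-yl)cyclopentane-1-carbaldehyde | CC(C)[C@]1(O)CC[C@](C)(CC=C)[C@H]1C=O | intermediate
12 | methallylmagnesium chloride, (2-methylprop-2-en-1-yl)magnesium chloride | CC(=C)C[Mg]Cl | starting material
13 | (1R,2S,3R)-2-[(1S)-1-hydroxy-3-methylbut-3-en-1-yl]-3-methyl-3-(prop-2-en-1-yl)-1-(propan-2-yl)cyclopentan-1-ol | CC(C)[C@]1(O)CC[C@](C)(CC=C)[C@H]1[C@@H](O)CC(C)=C | intermediate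
14 | (3R,3aS,4S,8aR)-6,8a-dimethyl-3-(propan-2-yl)-1,2,3,3a,4,5,8,8a-octahydroazulene-3,4-diol | CC(C)[C@]1(O)CC[C@]2(C)CC=C(C)C[C@H](O)[C@H]21 | intermediate
15 | 8α,9α-epoxydaucane-4β,6α-diol | CC(C)[C@]1(O)CC[C@]2(C)C[C@@H]3O[C@]3(C)C[C@H](O)[C@H]21 | intermediate
16 | 4-acetoxybenzoyl chloride | CC(=O)Oc1ccc(cc1)C(Cl)=O | starting material
17 | 6-(4-acetoxybenzoate) of 15 | CC(C)[C@]1(O)CC[C@]2(C)C[C@@H]3O[C@]3(C)C[C@H](OC(=O)c3ccc(OC(C)=O)cc3)[C@H]21 | intermediate
18 | target | CC(C)[C@]1(O)CC[C@]2(C)C[C@@H]3O[C@]3(C)C[C@H](OC(=O)c3ccc(O)cc3)[C@H]21 | target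

Total step count: 11. Longest linear sequence: 11 steps (1 to 18).

Steps most likely to fail

Step 5. The α-silyl radical may take the allyl group from the stannane before it cyclizes, or the chain may die at the hindered tertiary radical. The fallback is an ionic route that sets out from 5 and comes back at 11, replacing steps 4 to 7. Hydroxyl-directed epoxidation of 5 (VO(acac)2, t-BuOOH, CH2Cl2) should give 5-methyl-2-(propan-2-yl)-6-oxabicyclo[3.1.0]hexan-2-ol F3, with the oxirane cis to the hydroxyl. Allyltrimethylsilane with TiCl4 at −78 °C should open the oxirane at its tertiary carbon with inversion (Hosomi–Sakurai-type epoxide opening), which places the allyl group anti to the C5 oxygen and gives 3-methyl-3-(prop-2-en-1-yl)-1-(propan-2-yl)cyclopentane-1,2-diol F4. Dess–Martin oxidation of the secondary hydroxyl gives (2R,5R)-2-hydroxy-5-methyl-5-(prop-2-en-1-yl)-2-(propan-2-yl)cyclopentan-1-one F5. Dimethylsulfonium methylide (Corey–Chaykovsky reaction) adds one carbon as 7-methyl-7-(prop-2-en-1-yl)-4-(propan-2-yl)-1-oxaspiro[2.4]heptan-4-ol F6. Meinwald rearrangement with MgBr2·OEt2 then gives the aldehyde, whose epimerizable C5 should settle with the formyl group cis to the hydroxyl, that is as 11.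

Step 3. Decarbonylation of the hindered, fully substituted enal may be slow, and the tertiary allylic alcohol may lose water at the temperature needed. The fallback sets out from 3 and comes back at 5, bypassing the enal. Pinnick oxidation (NaClO2, NaH2PO4, 2-methylbut-2-ene) gives (3S)-3-hydroxy-6-oxo-3-(propan-2-yl)heptanoic acid F1. Nucleophile-catalysed aldol lactonization (2-chloro-1-methylpyridinium iodide, 4-pyrrolidinopyridine, i-Pr2NEt, CH2Cl2) joins the acid α-carbon to the ketone and closes 2-hydroxy-5-methyl-2-(propan-2-yl)-6-oxabicyclo[3.2.0]heptan-7-one F2. Thermolysis in xylene at about 140 °C extrudes CO2 by a stereospecific retro-[2+2] and gives 5.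

Step 8. Facial selectivity at the aldehyde may be poor if the very fast allylic Grignard addition outruns chelate control, and the magnesium alkoxide may open by retro-aldol cleavage. The fallback sets out from 11 and comes back at 13 under reagent control: Brown methallylation with (−)-B-methallyldiisopinocampheylborane (from (+)-α-pinene) in Et2O at −78 °C, then NaOH/H2O2 work-up. This enantiomer of the neutral, non-basic reagent is the one expected to deliver the (S)-carbinol; no new compound is made (F0).

Further compounds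
F1 | step 3 | (3S)-3-hydroxy-6-oxo-3-(propan-2-yl)heptanoic acid | CC(C)[C@@](O)(CC(O)=O)CCC(C)=O
F2 | step 3 | 2-hydroxy-5-methyl-2-(propan-2-yl)-6-oxabicyclo[3.2.0]heptan-7-one (carbinol carbon as in 3) | CC(C)[C@]1(O)CCC2(C)OC(=O)C12
F3 | step 5 | 5-methyl-2-(propan-2-yl)-6-oxabicyclo[3.1.0]hexan-2-ol (oxirane cis to the hydroxyl) | CC(C)[C@]1(O)CC[C@@]2(C)O[C@@H]12
F4 | step 5 | 3-methyl-3-(prop-2-en-1-yl)-1-(propan-2-yl)cyclopentane-1,2-diol (hydroxyls cis, allyl trans to both) | CC(C)[C@]1(O)CC[C@](C)(CC=C)[C@H]1O
F5 | step 5 | (2R,5R)-2-hydroxy-5-methyl-5-(prop-2-en-1-yl)-2-(propan-2-yl)cyclopentan-1-one | CC(C)[C@]1(O)CC[C@](C)(CC=C)C1=O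
F6 | step 5 | 7-methyl-7-(prop-2-en-1-yl)-4-(propan-2-yl)-1-oxaspiro[2.4]heptan-4-ol (mixture at the spiro carbon) | CC(C)[C@]1(O)CC[C@](C)(CC=C)C12CO2
F0 | step 8 | none | none
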